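**Assumption:** Aspidin AB has no stereocentres, so no enantiocontrol is needed. The bis-enol/trione part is drawn as the tautomer given in the target SMILES.

## Retrosynthetic overview
1. Aspidin AB is disconnected at the aryl–CH2 bond. An aryl radical from iodide **15** adds to the CH2 terminus of a transient 6-methylene-trione (from acetylfilicinic acid **6** and CH2O), in a photochemical XAT/Giese coupling. This is the key step, and the benzyl ether of the para-OH is removed last.
2. Iodide **15** comes from 2-methylphloroglucinol (**10**) by butyrylation, 4-O-benzylation, 2-O-methylation and iodination. The aromatic ring of **10** is made by a double Claisen (Dieckmann) sequence from 2,4-hexanedione and dimethyl carbonate.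
3. Acetylfilicinic acid **6** comes from methyl isobutyrate and diketene by acetoacetylation, Weiler-dianion Dieckmann cyclisation and C-acetylation.
4. Ring order: filicinic ring, then arene ring, then the CH2 bridge last.

## Route

**Step 1**
Reactants: **1** methyl isobutyrate; **2** diketene
Product: **3** methyl 2,2-dimethyl-3,5-dioxohexanoate
Conditions: LDA (1.0 equiv), THF, −78 °C; add **2**, −78 → 0 °C; NH4Cl
Reagents that add atoms: none
Why: The ester enolate opens diketene at its lactone C=O (acetoacetylation), which installs the CMe2 quaternary centre flanked by the future C1 and C3 carbonyls.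

**Step 2**
Reactant: **3**
Product: **4** filicinic acid (2,2-dimethylcyclohexane-1,3,5-trione)
Conditions: LDA (2.3 equiv), THF, −78 °C → reflux; then 2 M HCl
Reagents that add atoms: none
Why: Weiler dianion formation at C4 and C6, then a Dieckmann/Claisen closure of C6 onto the ester. The ester is α-quaternary and cannot enolise, so it stays electrophilic. The product trione enolate drives the reaction and MeOH is lost.

**Step 3**
Reactants: **4**; **5** acetic acid
Product: **6** 2-acetyl-4,4-dimethylcyclohexane-1,3,5-trione (acetylfilicinic acid)
Conditions: DCC (1.1 equiv), DMAP (2 equiv), CH2Cl2, 0 °C → rt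
Reagents that add atoms: none
Why: DCC/DMAP acylation of the cyclic 1,3-dicarbonyl proceeds by O-acylation then 1,3-acyl shift to carbon. The two CH2 sites of **4** are equivalent, and one equivalent of acid gives the mono-C-acetyl product.

**Step 4**
Reactants: **7** 2,4-hexanedione; **8** dimethyl carbonate
Product: **9** methyl 3,5-dioxoheptanoate
Conditions: NaH (1 equiv), THF, 0 °C; n-BuLi (1 equiv); then **8** (1.5 equiv), 0 → 25 °C; HCl
Reagents that add atoms: none
Why: Weiler dianion chemistry; the second deprotonation occurs at the less hindered CH3 terminus, so Claisen acylation by dimethyl carbonate gives the β-keto ester at that end and places the future ring methyl correctly.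

**Step 5**
Reactant: **9**
Product: **10** 2-methylbenzene-1,3,5-triol (2-methylphloroglucinol)
Conditions: t-BuOK (3 equiv), DMSO, 60 °C; 2 M HCl
Reagents that add atoms: none
Why: Intramolecular Dieckmann closure of the ethyl-terminus carbanion onto the methyl ester, then tautomerisation to the aromatic triol. The ethyl CH2 becomes the C–Me carbon.

**Step 6**
Reactants: **10**; **11** butyric acid
Product: **12** 1-(2,4,6-trihydroxy-3-methylphenyl)butan-1-one
Conditions: BF3·OEt2, 80 °C, 3 h
Reagents that add atoms: none
Why: BF3-mediated Friedel–Crafts acylation of a phloroglucinol. The two free ring positions of **10** are equivalent, so only one regioisomer forms.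

**Step 7**
Reactant: **12**
Product: **13** 1-[4-(benzyloxy)-2,6-dihydroxy-3-methylphenyl]butan-1-one
Conditions: BnBr (1.0 equiv), K2CO3 (1 equiv), acetone, 50 °C
Reagents that add atoms: benzyl bromide, BrCc1ccccc1
Why: Williamson alkylation goes at the most acidic OH, the one para to the acyl group. The two ortho OH groups are much less acidic, and one is H-bonded to the carbonyl.

**Step 8**
Reactant: **13**
Product: **14** 1-[4-(benzyloxy)-6-hydroxy-2-methoxy-3-methylphenyl]butan-1-one
Conditions: MeI (1.5 equiv), K2CO3, acetone, reflux
Reagents that add atoms: methyl iodide, CI
Why: Williamson O-methylation of the non-chelated ortho OH, which is flanked by Me and acyl. This sets the OMe/Me/acyl pattern of the target.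

**Step 9**
Reactant: **14**
Product: **15** 1-[4-(benzyloxy)-6-hydroxy-5-iodo-2-methoxy-3-methylphenyl]butan-1-one
Conditions: NIS (1.05 equiv), MeCN, 0 °C → rt
Reagents that add atoms: N-iodosuccinimide, O=C1CCC(=O)N1I
Why: Electrophilic iodination at the only free, highly activated ring carbon, which lies between the two oxygens. This gives the future bridge position without regiochemistry problems.

**Step 10**
Reactants: **15**; **6**; **16** paraformaldehyde
Product: **17** benzyl-protected aspidin AB
Conditions: 4CzIPN (2 mol%), DIPEA (4 equiv), **6** (2 equiv), (CH2O)n (4 equiv), DMF, blue LEDs (455 nm), 40 °C, 24 h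
Reagents that add atoms: none
Why: Proposed new method: DIPEA•+ loses a proton to give an α-aminoalkyl radical, which abstracts iodine from **15** (halogen-atom transfer) to give the aryl radical. The aryl radical adds to the CH2 terminus of the 6-methylene-trione formed in situ from **6** and CH2O (amine-catalysed Knoevenagel). The resulting electrophilic α,α-diacyl radical is reduced and protonated, forming the new Ar–CH2–C bond. The closest known reaction types are XAT-initiated aryl-radical Giese addition and photoredox radical–polar crossover. The arene is fully substituted, so ionic Friedel–Crafts/Michael reaction cannot compete. The product is acidified to its enol form.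

**Step 11**
Reactant: **17**
Product: **18** aspidin AB
Conditions: H2 (1 atm), 10% Pd/C, EtOAc, rt, 2 h
Reagents that add atoms: none (H2 only adds hydrogen)
Why: Hydrogenolysis of the aryl benzyl ether frees the 4-OH. The H-bonded aryl ketone, the trione enols and the methyl ether are untouched.

## Compound list
1 | methyl isobutyrate | COC(=O)C(C)C | starting material
2 | diketene | C=C1CC(=O)O1 | starting material
3 | methyl 2,2-dimethyl-3,5-dioxohexanoate | COC(=O)C(C)(C)C(=O)CC(C)=O | intermediate
4 | filicinic acid | CC1(C)C(=O)CC(=O)CC1=O | intermediate
5 | acetic acid | CC(=O)O | starting material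
6 | 2-acetyl-4,4-dimethylcyclohexane-1,3,5-trione | CC(=O)C1=C(O)CC(=O)C(C)(C)C1=O | intermediate
7 | 2,4-hexanedione | CCC(=O)CC(=O)C | starting material
8 | dimethyl carbonate | COC(=O)OC | starting material
9 | methyl 3,5-dioxoheptanoate | CCC(=O)CC(=O)CC(=O)OC | intermediate
10 | 2-methylphloroglucinol | Cc1c(O)cc(O)cc1O | intermediate
11 | butyric acid | CCCC(=O)O | starting material
12 | 1-(2,4,6-trihydroxy-3-methylphenyl)butan-1-one | CCCC(=O)c1c(O)cc(O)c(C)c1O | intermediate
13 | 1-[4-(benzyloxy)-2,6-dihydroxy-3-methylphenyl]butan-1-one | CCCC(=O)c1c(O)cc(OCc2ccccc2)c(C)c1O | intermediate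
14 | 1-[4-(benzyloxy)-6-hydroxy-2-methoxy-3-methylphenyl]butan-1-one | CCCC(=O)c1c(O)cc(OCc2ccccc2)c(C)c1OC | intermediate
15 | 1-[4-(benzyloxy)-6-hydroxy-5-iodo-2-methoxy-3-methylphenyl]butan-1-one | CCCC(=O)c1c(O)c(I)c(OCc2ccccc2)c(C)c1OC | intermediate
16 | paraformaldehyde (CH2O) | C=O | starting material
17 | benzyl-protected aspidin AB | CCCC(=O)c1c(O)c(CC2=C(O)C(C)(C)C(=O)C(C(C)=O)=C2O)c(OCc2ccccc2)c(C)c1OC | intermediate
18 | aspidin AB | CCCC(=O)c1c(O)c(CC2=C(O)C(C)(C)C(=O)C(C(C)=O)=C2O)c(O)c(C)c1OC | target

## Totals
Total steps: 11. Longest linear sequence: 8 (7 → 9 → 10 → 12 → 13 → 14 → 15 → 17 → 18, counting steps 4–11). Steps 1–2 and 4–5 could each be telescoped.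

## Three steps most likely to fail
1. **Step 10 (key radical coupling).** Hydrodeiodination of the aryl radical, or decomposition of the methylene-trione, would compete.
   Fallback (different approach): generate the aryl radical from **15** with a silane/Et3B chain process, and use isolated 6,6'-methylene-bis(acetylfilicinic acid) as a stable methylene-trione donor.
2. **Step 5 (Claisen ring closure of an enolisable ester).** O-Acylation to the 4-hydroxy-2-pyranone, or a low concentration of the C6 carbanion, would lower the yield.
   Fallback (different approach): close the ring by a Lewis-acid-mediated Mukaiyama-type acylation of the bis(silyl enol ether) of **9** (TMSOTf/Et3N, then TiCl4).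
3. **Step 1 (diketene acylation of the hindered ester enolate).** Enolate attack may be sluggish or give O-acylation.
   Fallback (different approach): form the ring by Boehm-type exhaustive C-methylation of phloroglucinol made from acetylacetone and dimethyl carbonate, then isolate the 2,2-dimethyl congener.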